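- Substrate is charged at 0.40 M, less than the 0.440 M of partner, so substrate is the limiting reagent and partner holds a surplus of 0.0400 M.

| setting | amber | blue | grey |
|---|---|---|---|
| substrate | 0.40 M (fed, over 20 min) | 0.40 M | 0.40 M |
| partner | 0.440 M | 0.440 M | 0.440 M (fed, over 20 min) |
| time | 1.5 h | 1.5 h | 1.5 h |
| remark | all else is in the flask from the start; the feed brings no volume worth counting | everything together at the start | all else is in the flask from the start; the feed brings no volume worth counting |

    substrate + partner ⇌ adduct (K1 = 46 L mol⁻¹, k1 = 0.28 L mol⁻¹ min⁻¹)
    adduct → target (k2 = 0.13 min⁻¹)
    target ⇌ isomer of the product (K3 = 0.41, k3 = 0.0040 min⁻¹)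

- the flask that comes out highest in amount of target, in percent of the substrate charged, or "all alike" when all lie within 1.5 percentage points (amber / blue / grey / all alike)
- target at the end, in percent of the substrate charged, amber
- target at the end, in percent of the substrate charged, blue
- target at the end, in percent of the substrate charged, grey

- I start with the balance of substrate in blue: adduct takes one of each reagent, so [partner] stays [substrate] plus that surplus, and the second-order loss integrates in closed form. With the first step taken as one-way, 4.96 % of the substrate remains after 1.5 h.
- I guess that target in blue is born about 16.6 min in, adding the second-order time of substrate to the lifetime of adduct.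
- Target and isomer relax at 0.0138 min⁻¹ towards 70.9 % target, so blue keeps 81.5 % as target of what has passed. With adduct counted as passed, that makes target in blue 77.5 %.
- I run amber and grey, each fed over 20 min, on the same clocks started half the feed later. In amber and grey less has passed than in blue, but 83.1 % stays target, which gives 78.2 %. I commit to all alike.
- The weak link is the one-way first step. Adduct returns at 0.00609 min⁻¹ against 0.13 min⁻¹ forward, a share of 4.47 %, so the working constant falls to 0.267 L mol⁻¹ min⁻¹.
- With that constant, substrate left in blue stands at 5.32 %. This is the leftover share: the surplus divided by the larger charge times e to the constant times surplus times time, less the smaller charge, which gives the unreacted fraction of the smaller charge.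
- My target becomes 77.2 % for blue and 77.9 % for the fed flasks, a gap of 0.70 percentage points, under the margin of 1.5 points.
- The forecast says all alike, with amber 77.9 %, blue 77.6 % and grey 78 %, which puts blue higher than my figure. Of feeding against an early start it says: “These effects nearly cancel”.
- The simulation gives all alike: amber 77.6 %, blue 77.4 %, grey 77.6 %.
- Blue ends with substrate at 5.47 %, beside my leftover share of 5.32 %. Its neighbour, charged with 1.6 M of substrate, turns the balance round: partner is now the smaller charge, and the surplus is 1.16 M of substrate. In that neighbour of blue the exponent becomes 27.9, so the leftover share of partner is hardly any, and the surplus is 72.5 % of the substrate charged. That neighbour of blue ends with substrate at 72.5 % and target at 22.2 %.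

(Its constants are made up, and the outcome is calculated.)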